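**Retrosynthetic overview**
1. Feature: the cis-fused hydroazulene (cycloheptane C2–C6/C9/C26 with exocyclic C1=C2 and gem-dimethyl C6; cyclopentane C9–C12/C26 with quaternary C12) is a drimane trans-decalin (rings C2–C6/C9 and C2/C9–C12/C26) in which C9 has moved from C2 to C26.
2. Last ring: the γ-lactone closes at C20–C25 by catalyst-controlled dirhodium carbene insertion into C20–H of the O22 diazoacetate; C21 comes from a vinyl group (ethenolysis, then anti-Markovnikov hydroboration).
3. C14–C15 by Wittig–Still [2,3] shift on a (Z)-C14=C20 allylic ether whose (S)-carbinol (Noyori reduction of an ynone) dictates C14; the chain grows from the C14 aldehyde.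
4. Both carbocycles at once: C9–C26 by Wagner–Meerwein shift on ionisation of the equatorial C26 mesylate of the trans-decalin (six→five and six→seven), ending with proton loss from C1.
5. The decalin comes from (+)-sclareolide: the two lactone carbons are excised (selenoxide elimination, ozonolysis), the C12 oxygen is removed and C12 is hydroxymethylated. Ring order: decalin (chiral pool) → cyclopentane + cycloheptane (step 8) → lactone (step 22).

Key step: step 8

Remark: atoms carry the numbers of the target SMILES read left to right, also in the decalin intermediates; β is the face of the angular methyl C1, α the opposite face.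

**Step 1**
Reactants: 1 (+)-sclareolide
Product: 3 butenolide (9(11)-dehydrosclareolide), via α-phenylselanyl lactone 2 (not isolated)
Conditions: LDA, THF, −78 °C; PhSeBr; then AcOH, 30% H2O2, 0 → 25 °C
Reagents that add atoms: none
Why: α-Selenenylation of the lactone enolate should occur on the α face (the β face is covered by the axial methyls C13 and C1), which puts selenium cis to H-26, so the selenoxide formed in the same flask undergoes syn selenoxide elimination toward C26; C26 becomes sp2 and no stereocentre is created.

**Step 2**
Reactants: 3 butenolide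
Product: 5 ketol (C26 ketone with 12α-OH), via keto glyoxylate 4 (not isolated)
Conditions: O3, CH2Cl2/MeOH, −78 °C; Me2S; then K2CO3 (cat.), MeOH, 0 °C
Reagents that add atoms: ozone, O=[O+][O-]
Why: Ozonolysis cleaves the C26=CH bond to the C26 ketone and a glyoxylate ester on the C12 oxygen, and glyoxylates are transesterified by methanol under mild carbonate catalysis, so both lactone carbons leave.

**Step 3**
Reactants: 5 ketol
Product: 6 decalone (C13 methyl equatorial)
Conditions: SmI2 (2.5 equiv), THF/HMPA, MeOH, −78 → 0 °C
Reagents that add atoms: none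
Why: Samarium diiodide reduction of an α-oxygenated ketone: the ketyl expels the C12 oxygen and the samarium enolate is protonated, the methyl ending mainly equatorial; this configuration is erased again in step 4.

**Step 4**
Reactants: 6 decalone; 7 formaldehyde
Product: 8 12α-hydroxymethyl decalone
Conditions: LDA, THF, −78 → 0 °C; then monomeric CH2O (cracked paraformaldehyde), −78 °C; NH4Cl
Reagents that add atoms: none
Why: The ketone can enolise only toward C12 (C2 is quaternary), and the aldol addition of the lithium enolate to formaldehyde (hydroxymethylation) should take place on the α face because the β trajectory is syn-axial to the angular methyl C1, giving CH2OH equatorial (α) and methyl C13 axial (β).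

**Step 5**
Reactants: 8 12α-hydroxymethyl decalone
Product: 9 TIPS ether of 8
Conditions: TIPSOTf, 2,6-lutidine, CH2Cl2, 0 °C
Reagents that add atoms: triisopropylsilyl trifluoromethanesulfonate, CC(C)[Si](C(C)C)(C(C)C)OS(=O)(=O)C(F)(F)F
Why: Silylation of the neopentyl primary alcohol with the silyl triflate and a hindered base avoids retro-aldol cleavage, and the bulky TIPS group makes the ether oxygen a poor neighbouring group for step 8.

**Step 6**
Reactants: 9 TIPS ether of 8
Product: 10 equatorial (26β) decalinol
Conditions: LiAlH4, Et2O, 0 → 35 °C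
Reagents that add atoms: none
Why: Hydride reduction of the hindered ketone: the β face of the carbonyl is flanked by the two axial methyls C1 and C13, so hydride should enter axially from the α face and give the equatorial (β) alcohol, whose C–O bond is antiperiplanar to C2–C9.

**Step 7**
Reactants: 10 equatorial decalinol
Product: 11 equatorial decalyl mesylate with silyloxymethyl arm
Conditions: MsCl, Et3N, CH2Cl2, −20 → 0 °C; cold work-up, used at once
Reagents that add atoms: methanesulfonyl chloride, CS(=O)(=O)Cl
Why: Mesylation through sulfene reaches even an alcohol flanked by two quaternary carbons and leaves the C26–O configuration untouched.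

**Step 8**
Reactants: 11 equatorial decalyl mesylate
Product: 12 cis-hydroazulene with exocyclic C1=C2 methylene and CH2OTIPS arm
Conditions: 2,6-di-tert-butyl-4-methylpyridine (3 equiv), (CF3)2CHOH/CH2Cl2 (1:4), 0 → 40 °C
Reagents that add atoms: none
Why: Ionisation of the equatorial C26–O bond is helped by the antiperiplanar C2–C9 bond, so C9 shifts from C2 to C26 (Wagner–Meerwein 1,2-shift) and the tertiary C2 cation then gives up a proton of methyl C1 to the hindered pyridine. The closest known reaction type is the solvolytic rearrangement of 1-decalyl sulfonates with an adjacent angular methyl group to hydroazulenes. Neither ring is closed end to end: the cyclopentane (C9–C12, C26) arises by six-to-five contraction and the cycloheptane (C2–C6, C9, C26) by six-to-seven expansion, both through the one new C9–C26 bond. C26 is set by inversion (C9 enters anti to the leaving mesylate) and C9 migrates with retention, which turns the trans-decalin into the cis-fused bicycle. Migration of C9 rather than C11 is secured by the better migrating tertiary carbon and by the fact that a C11 shift would put the cation on C12 next to the electron-withdrawing silyloxymethyl group; substitution and β-elimination are excluded because C26 lies between two quaternary carbons. Proton loss from C1 rather than C3 or C26 rests on the bulk of the base and the exposed methyl group, and the ether oxygen cannot capture the C2 cation because C14 and C2 are trans on the new cyclopentane.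

**Step 9**
Reactants: 12 cis-hydroazulene TIPS ether
Product: 13 hydroazulene primary alcohol
Conditions: TBAF, THF, 50 °C
Reagents that add atoms: none
Why: Fluoride-induced desilylation cleaves the Si–O bond of the neopentyl TIPS ether and touches nothing else in the hydrocarbon.

**Step 10**
Reactants: 13 hydroazulene primary alcohol
Product: 14 C14 aldehyde
Conditions: Dess–Martin periodinane, NaHCO3, CH2Cl2, 20 °C
Reagents that add atoms: none
Why: Dess–Martin oxidation gives an aldehyde without α-hydrogen, which cannot epimerise, and a carbonyl-ene reaction with C1=C2 is impossible because C14 and C2 are trans on the cyclopentane.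

**Step 11**
Reactants: 14 C14 aldehyde; 15 dimethyl (1-diazo-2-oxopropyl)phosphonate
Product: 16 terminal alkyne (C14≡C20)
Conditions: K2CO3, MeOH, 0 → 20 °C
Reagents that add atoms: none
Why: Ohira–Bestmann (Seyferth–Gilbert) homologation converts a non-enolisable aldehyde into the terminal alkyne under mild carbonate conditions and adds C20.

**Step 12**
Reactants: 16 terminal alkyne; 17 N-methoxy-N-methylacetamide
Product: 19 ynone, via lithium acetylide 18 (not isolated)
Conditions: n-BuLi, THF, −78 °C; then 17, −78 → 0 °C; cold NH4Cl quench
Reagents that add atoms: none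
Why: Weinreb ketone synthesis: the acetylide adds once to the amide to give a chelated tetrahedral adduct that releases the ynone only on the cold quench, so over-addition is avoided.

**Step 13**
Reactants: 19 ynone
Product: 20 (S)-propargylic alcohol
Conditions: Ru[(S,S)-TsDPEN](p-cymene) (1 mol%), i-PrOH, 25 °C
Reagents that add atoms: none
Why: Noyori asymmetric transfer hydrogenation of an alkynyl methyl ketone is chemoselective for C=O and catalyst-controlled (the nearest stereocentre lies three bonds away across the linear alkyne); the (S,S) catalyst should give the (S)-carbinol, the sense usual for alkynyl methyl ketones.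

**Step 14**
Reactants: 20 (S)-propargylic alcohol
Product: 21 (S,Z)-allylic alcohol
Conditions: H2 (1 atm), Lindlar catalyst, quinoline, EtOAc, 20 °C
Reagents that add atoms: none
Why: Lindlar semi-hydrogenation adds hydrogen syn to the alkyne and stops at the (Z)-alkene, and the hindered 1,1-disubstituted C1=C2 bond should not be reduced on the poisoned catalyst.

**Step 15**
Reactants: 21 (S,Z)-allylic alcohol; 22 tributyl(iodomethyl)stannane
Product: 23 (tributylstannyl)methyl ether
Conditions: KH, THF, 0 °C; then 22, 18-crown-6 (cat.), 20 °C
Reagents that add atoms: none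
Why: Williamson alkylation of the potassium alkoxide with the reactive iodomethylstannane gives the ether needed for tin–lithium exchange.

**Step 16**
Reactants: 23 (tributylstannyl)methyl ether
Product: 25 homoallylic alcohol with (R)-C14 and (E)-propenyl group, via lithiomethyl ether 24 (not isolated)
Conditions: n-BuLi, THF, −78 °C; NH4Cl
Reagents that add atoms: none
Why: Wittig–Still [2,3]-sigmatropic rearrangement: the lithiomethyl ether bonds to C14 suprafacially, on the face that carries the C–O bond, and since allylic strain with the quaternary C12 in the (Z)-alkene forces the carbinol hydrogen into the alkene plane, the (S)-carbinol is transferred to (R)-C14 (CH2OH = C15) with an (E)-alkene, so C14 is set by the carbinol and not by the ring, whose branches C11 and C26 look alike from the α face.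

**Step 17**
Reactants: 25 homoallylic alcohol
Product: 26 acetate of 25
Conditions: Ac2O, pyridine, DMAP (cat.), CH2Cl2, 20 °C
Reagents that add atoms: acetic anhydride, CC(=O)OC(C)=O
Why: Standard acylation installs the acetate of the target before the second primary alcohol is made.

**Step 18**
Reactants: 26 acetate of 25; 27 ethylene
Product: 28 vinyl compound (C14 bearing CH2OAc and vinyl)
Conditions: ethylene (3 bar), Hoveyda–Grubbs second-generation catalyst (5 mol%), 1,4-benzoquinone (10 mol%), toluene, 50 °C
Reagents that add atoms: none
Why: Ethenolysis (olefin cross-metathesis with ethylene) should truncate the (E)-propenyl group to vinyl, the ruthenium methylidene adding with the metal on the unhindered CH–CH3 carbon; exchange at the exocyclic C1=C2 methylene is degenerate and ring closure onto it would need a trans-fused bicyclo[3.3.0]octene.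

**Step 19**
Reactants: 28 vinyl compound
Product: 30 primary alcohol (C21–OH), via alkyl disiamylborane 29 (not isolated)
Conditions: Sia2BH (1.3 equiv, from BH3·SMe2 and 2-methyl-2-butene), THF, −10 → 0 °C; then 30% H2O2, aq. NaOAc, 0 → 20 °C
Reagents that add atoms: hydrogen peroxide, OO
Why: Anti-Markovnikov hydroboration–oxidation with disiamylborane, which adds much faster to a monosubstituted vinyl group than to a 1,1-disubstituted alkene, should give the primary alcohol at C21, and buffered peroxide spares the acetate.

**Step 20**
Reactants: 30 primary alcohol; 31 bromoacetyl bromide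
Product: 32 bromoacetate
Conditions: pyridine, CH2Cl2, 0 °C
Reagents that add atoms: none
Why: Acylation of the primary alcohol with the acid bromide brings in C23 and C25.

**Step 21**
Reactants: 32 bromoacetate
Product: 33 diazoacetate
Conditions: TsNHNHTs, DBU, THF, 0 °C
Reagents that add atoms: N,N′-ditosylhydrazine, Cc1ccc(cc1)S(=O)(=O)NNS(=O)(=O)c1ccc(C)cc1
Why: N-Alkylation of the ditosylhydrazine by the bromoacetate and twofold sulfinate elimination give the diazoacetate under conditions mild enough for the acetate.

**Step 22**
Reactants: 33 diazoacetate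
Product: 34 CNP0235949.1
Conditions: Rh2(4S-MPPIM)4 (1 mol%), CH2Cl2, 40 °C, slow addition of 33
Reagents that add atoms: none
Why: Intramolecular dirhodium carbene C–H insertion of a primary alkyl diazoacetate closes the five-membered lactone at C20 (the six-ring alternative at C14–H is shielded and inductively deactivated), and the chiral carboxamidate ligand selects between the two diastereotopic C20 hydrogens, the 4S catalyst being chosen by analogy with the sense of induction for 3-substituted propyl diazoacetates, so that (R)-C20 is set under catalyst control.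

**Compound list**
1 | (+)-sclareolide | C[C@]12CCCC(C)(C)[C@@H]1CC[C@@](C)(OC3=O)[C@@H]2C3 | starting material
2 | α-phenylselanyl sclareolide (PhSe on the lactone CH2, cis to H-26) | C[C@]12CCCC(C)(C)[C@@H]1CC[C@@](C)(OC3=O)[C@@H]2[C@@H]3[Se]c4ccccc4 | intermediate
3 | butenolide, 9(11)-dehydrosclareolide (C26=CH–C(=O)–O–C12) | C[C@]12CCCC(C)(C)[C@@H]1CC[C@@](C)(OC3=O)C2=C3 | intermediate
4 | C26 ketone with glyoxylate ester on the C12 oxygen | C[C@]12CCCC(C)(C)[C@@H]1CC[C@@](C)(OC(=O)C=O)C2=O | intermediate
5 | ketol: trans-fused 2-hydroxy-2,5,5,8a-tetramethyloctahydronaphthalen-1(2H)-one, OH α (equatorial), CH3 β on C12 | C[C@]12CCCC(C)(C)[C@@H]1CC[C@@](C)(O)C2=O | intermediate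
6 | decalone: trans-fused 2,5,5,8a-tetramethyloctahydronaphthalen-1(2H)-one, C13 methyl equatorial (α) | C[C@]12CCCC(C)(C)[C@@H]1CC[C@@H](C)C2=O | intermediate
7 | formaldehyde | C=O | starting material
8 | 12α-hydroxymethyl decalone (CH2OH α equatorial, CH3 β axial on C12) | C[C@]12CCCC(C)(C)[C@@H]1CC[C@@](C)(CO)C2=O | intermediate
9 | TIPS ether of 8 | C[C@]12CCCC(C)(C)[C@@H]1CC[C@@](C)(CO[Si](C(C)C)(C(C)C)C(C)C)C2=O | intermediate
10 | equatorial (26β) decalinol with 12α-CH2OTIPS | C[C@]12CCCC(C)(C)[C@@H]1CC[C@@](C)(CO[Si](C(C)C)(C(C)C)C(C)C)[C@@H]2O | intermediate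
11 | equatorial decalyl mesylate with silyloxymethyl arm | C[C@]12CCCC(C)(C)[C@@H]1CC[C@@](C)(CO[Si](C(C)C)(C(C)C)C(C)C)[C@@H]2OS(C)(=O)=O | intermediate
12 | cis-hydroazulene with exocyclic C1=C2 methylene and CH2OTIPS arm on C12 | C=C1CCCC(C)(C)[C@@H]2CC[C@@](C)(CO[Si](C(C)C)(C(C)C)C(C)C)[C@H]12 | intermediate
13 | hydroazulene primary alcohol (CH2OH on C12) | C=C1CCCC(C)(C)[C@@H]2CC[C@@](C)(CO)[C@H]12 | intermediate
14 | hydroazulene C14 aldehyde | C=C1CCCC(C)(C)[C@@H]2CC[C@@](C)(C=O)[C@H]12 | intermediate
15 | dimethyl (1-diazo-2-oxopropyl)phosphonate | CC(=O)C(=[N+]=[N-])P(=O)(OC)OC | starting material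
16 | terminal alkyne (ethynyl on C12) | C=C1CCCC(C)(C)[C@@H]2CC[C@@](C)(C#C)[C@H]12 | intermediate
17 | N-methoxy-N-methylacetamide | CON(C)C(C)=O | starting material
18 | lithium acetylide of 16 | C=C1CCCC(C)(C)[C@@H]2CC[C@@](C)(C#C[Li])[C@H]12 | intermediate
19 | ynone (3-oxobut-1-ynyl on C12) | C=C1CCCC(C)(C)[C@@H]2CC[C@@](C)(C#CC(C)=O)[C@H]12 | intermediate
20 | (S)-propargylic alcohol | C=C1CCCC(C)(C)[C@@H]2CC[C@@](C)(C#C[C@@H](O)C)[C@H]12 | intermediate
21 | (S,Z)-allylic alcohol | C=C1CCCC(C)(C)[C@@H]2CC[C@@](C)(/C=C\[C@@H](O)C)[C@H]12 | intermediate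
22 | tributyl(iodomethyl)stannane | CCCC[Sn](CCCC)(CCCC)CI | starting material
23 | (tributylstannyl)methyl ether of 21 | C=C1CCCC(C)(C)[C@@H]2CC[C@@](C)(/C=C\[C@@H](OC[Sn](CCCC)(CCCC)CCCC)C)[C@H]12 | intermediate
24 | lithiomethyl ether of 21 | C=C1CCCC(C)(C)[C@@H]2CC[C@@](C)(/C=C\[C@@H](OC[Li])C)[C@H]12 | intermediate
25 | homoallylic alcohol: (R)-C14 bearing CH2OH (C15) and (E)-propenyl | C=C1CCCC(C)(C)[C@@H]2CC[C@@](C)([C@H](CO)/C=C/C)[C@H]12 | intermediate
26 | acetate of 25 | C=C1CCCC(C)(C)[C@@H]2CC[C@@](C)([C@H](COC(C)=O)/C=C/C)[C@H]12 | intermediate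
27 | ethylene | C=C | starting material
28 | vinyl compound: C14 bearing CH2OAc and vinyl | C=C1CCCC(C)(C)[C@@H]2CC[C@@](C)([C@H](COC(C)=O)C=C)[C@H]12 | intermediate
29 | alkyl disiamylborane (boron on C21) | C=C1CCCC(C)(C)[C@@H]2CC[C@@](C)([C@H](COC(C)=O)CCB(C(C)C(C)C)C(C)C(C)C)[C@H]12 | intermediate
30 | primary alcohol: C14 bearing CH2OAc and CH2CH2OH | C=C1CCCC(C)(C)[C@@H]2CC[C@@](C)([C@H](COC(C)=O)CCO)[C@H]12 | intermediate
31 | bromoacetyl bromide | BrCC(Br)=O | starting material
32 | bromoacetate of 30 | C=C1CCCC(C)(C)[C@@H]2CC[C@@](C)([C@H](COC(C)=O)CCOC(=O)CBr)[C@H]12 | intermediate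
33 | diazoacetate of 30 | C=C1CCCC(C)(C)[C@@H]2CC[C@@](C)([C@H](COC(C)=O)CCOC(=O)C=[N+]=[N-])[C@H]12 | intermediate
34 | CNP0235949.1 | C=C1CCCC(C)(C)[C@@H]2CC[C@@](C)([C@H](COC(C)=O)[C@@H]3COC(=O)C3)[C@H]12 | target

**Total step count:** 22. **Longest linear sequence:** 22 steps, from (+)-sclareolide.

**Steps most likely to fail**

Step 8. The C2 cation may lose its proton toward the ring (C3 or C26) instead of from methyl C1, the exocyclic alkene may be isomerised by the pyridinium salt, or C11 may shift in place of C9. The fallback sets out from 11 and comes back at 12. The ionisation is run in aqueous acetone over CaCO3, so that water captures the C2 cation and gives the tertiary alcohol F1. Dry HCl in CH2Cl2 at −40 °C turns F1, and by Markovnikov addition any olefin isomers formed with it, into the tertiary chloride F2. E2 elimination with potassium 3-ethylpentan-3-oxide in toluene then follows Hofmann orientation, the bulky alkoxide taking a hydrogen of the unhindered methyl group, and should give 12.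

Step 16. The carbanion may fail to reach the neopentyl terminus C14, so that a [1,2]-shift or protonation of the lithiomethyl ether competes with the [2,3] pathway. The fallback sets out from 21 and comes back at 25. Alcohol 21 is acetylated (Ac2O, DMAP) to the allylic acetate F3. Ireland–Claisen rearrangement (LDA, TMSCl, THF, −78 → 65 °C), whose six-membered transition state tolerates hindered termini and transfers the (S)-carbinol to C14 in the same suprafacial sense, should give the acid F4 with the (E)-propenyl group. The extra carbon is removed by Barton decarboxylative hydroxylation: the thiohydroxamate ester F5 (N-hydroxypyridine-2-thione, DCC) is treated with O2 and t-BuSH under visible light to give the hydroperoxide F6, which P(OMe)3 reduces to 25.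

Step 22. Catalyst control over the two diastereotopic C20 hydrogens may be insufficient (mismatch with the adjacent C14 centre), insertion may occur at C14–H, or the carbene may dimerise. The fallback sets out from 30 and comes back at 34. Alcohol 30 is oxidised (TEMPO, PhI(OAc)2, MeCN/H2O) to the acid F7, which is attached to (R)-4-benzyl-2-oxazolidinone (PivCl, Et3N, LiCl) to give the imide F8. Evans alkylation of its sodium (Z)-enolate (NaHMDS, THF, −78 °C) with methyl bromoacetate, the electrophile entering anti to the benzyl group, sets C20 in the alkylated imide F9. LiBH4/MeOH in Et2O at 0 °C removes the auxiliary reductively and gives the hydroxy ester F10, which should close to the lactone 34 with catalytic PPTS.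

**Further compounds**
F1 | step 8 | tertiary alcohol at C2 of the hydroazulene (C2 configuration not defined) | CC1(O)CCCC(C)(C)[C@@H]2CC[C@@](C)(CO[Si](C(C)C)(C(C)C)C(C)C)[C@H]12
F2 | step 8 | tertiary chloride at C2 of the hydroazulene (C2 configuration not defined) | CC1(Cl)CCCC(C)(C)[C@@H]2CC[C@@](C)(CO[Si](C(C)C)(C(C)C)C(C)C)[C@H]12
F3 | step 16 | allylic acetate of 21 | C=C1CCCC(C)(C)[C@@H]2CC[C@@](C)(/C=C\[C@@H](OC(C)=O)C)[C@H]12
F4 | step 16 | acid: C14 bearing CH2CO2H and (E)-propenyl | C=C1CCCC(C)(C)[C@@H]2CC[C@@](C)([C@H](CC(=O)O)/C=C/C)[C@H]12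
F5 | step 16 | thiohydroxamate (Barton) ester of F4 | C=C1CCCC(C)(C)[C@@H]2CC[C@@](C)([C@H](CC(=O)ON3C=CC=CC3=S)/C=C/C)[C@H]12
F6 | step 16 | hydroperoxide: C14 bearing CH2OOH and (E)-propenyl | C=C1CCCC(C)(C)[C@@H]2CC[C@@](C)([C@H](COO)/C=C/C)[C@H]12
F7 | step 22 | acid: C14 bearing CH2OAc and CH2CO2H | C=C1CCCC(C)(C)[C@@H]2CC[C@@](C)([C@H](COC(C)=O)CC(=O)O)[C@H]12
F8 | step 22 | N-acyl (R)-4-benzyl-2-oxazolidinone of F7 | C=C1CCCC(C)(C)[C@@H]2CC[C@@](C)([C@H](COC(C)=O)CC(=O)N3[C@H](Cc4ccccc4)COC3=O)[C@H]12
F9 | step 22 | alkylated imide with CH2CO2Me on C20 | C=C1CCCC(C)(C)[C@@H]2CC[C@@](C)([C@H](COC(C)=O)[C@@H](CC(=O)OC)C(=O)N3[C@H](Cc4ccccc4)COC3=O)[C@H]12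
F10 | step 22 | hydroxy ester: C20 bearing CH2OH and CH2CO2Me | C=C1CCCC(C)(C)[C@@H]2CC[C@@](C)([C@H](COC(C)=O)[C@@H](CC(=O)OC)CO)[C@H]12
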